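## The problem

CNP0099535.1 is a linear stilbenoid tetramer. Three trans-2-(4-hydroxyphenyl)-3-aryl-2,3-dihydrobenzofurans, called rings A, B and C here (each numbered O1, C2, C3, C3a, C4 to C7, C7a), are joined by two aryl–C(sp3) bonds, C3B–C4A and C3C–C4B; C3A carries a 3,5-dihydroxyphenyl group and C4C an (E)-3,4-dihydroxystyryl arm. All six stereocentres are benzylic. Within each ring the 2,3-trans relation is the stable one, and C2 can be corrected from C3 because the C2–O1 bond of a 4-oxyphenyl-substituted dihydrobenzofuran opens and recloses under acid; the three C3 centres cannot be corrected, and since ring B is (2S,3S) while rings A and C are (2R,3R), no single relay sets them all. Both inter-ring bonds end at flanked arene carbons (C4A next to C3aA, C4B next to C3aB), and on each resorcinol ring the new bond must go ortho to one oxygen and para to the other, never between the two. Ten free phenols (one catechol), three acid-labile benzylic ethers and a stilbene next to ring C, which is known to cyclise onto the neighbouring resorcinol ring under strong acid, restrict the late chemistry. The feature that opens a short route is arene A: C4A, which carries C3B, is meta to both oxygen-bearing carbons C6A and C7aA. That is exactly where the 3-substituent of a cyclobutenone ends up when the four-membered ring is annulated with an alkoxyalkyne, and the two oxygens emerge differentiated. A second feature is that (S)-naringenin holds ring B in latent form: shifting its C4a from C4 to C3 gives the dihydrobenzofuran with C2B correct and carbon handles at C3B and C4B.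

## Retrosynthesis

**Styryl arm last (35 ⇐ 34 ⇐ 32 + 33).** The C4C–alkene bond is cut first. All alkyl ethers must be cleaved with a strong Lewis acid, and a stilbene beside ring C would not survive that (seven-membered ring closure onto C5B). So the ethers are cleaved on bromide 30, the phenols are masked as acetates (32), and the arm arrives by Heck coupling with 3,4-diacetoxystyrene 33. Decaacetate 34 is then unmasked by mild methanolysis. The Heck step must tolerate a bromide flanked by C3aC.

**Ether cleavage (32 ⇐ 31 ⇐ 30).** Seven methyl ethers and the one ethyl ether of 30 are removed together to octaphenol 31. The dihydrobenzofurans may open at C2 under these conditions but reclose trans, because C3 is fixed.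

**Ring A (30 ⇐ 28 + 14; 28 ⇐ 25 + 26).** O1A–C2A and C2A–C3A are cut as a formal [4+1] annulation between o-quinone methide 29 (released from sulfone 28) and the ylide of the chiral sulfonium salt 14. C3aA–C3A is cut as an ortho-hydroxyalkylation of phenol 25 with 3,5-dimethoxybenzaldehyde 26. The alternative, coupling a finished ring A to C3B, would form an aryl–C(sp3) bond at a stereocentre. Here the free hydroxyl of 25 serves as O1A and as ortho-director. The forward steps must attack C3aA (para to ethoxy) despite its neighbour, and must control the face of 29 by the reagent.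

**Arene A (25 ⇐ 19 + 20), the key disconnection.** Three bonds of the benzo ring of ring A are cut (C7aA–C7A, C5A–C6A, C3aA–C7aA), leaving cyclobutenone 19 and ethoxyacetylene 20. The C3B–C4A bond is never made by coupling: C4A is the former carboxyl carbon on C3B. The precursor has one ring fewer, and the two oxygens of arene A are told apart for free.

**Cyclobutenone (19 ⇐ 18 ⇐ 16 + 17).** The four-membered ring comes from alkyne 16 and dichloroketene (from trichloroacetyl chloride 17), followed by zinc dechlorination of 18.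

**Ring C before arene A (16 ⇐ 11 + 14; 11 ⇐ 8 + 9).** Ring C is cut like ring A: [4+1] of quinone methide 15 (from sulfone 11) with the ylide of 14, and hydroxyalkylation of 3-bromo-5-methoxyphenol 9 by aldehyde 8. It is placed before the benzannulation on purpose. A cation or quinone methide at C3C would have C5A of arene A within reach for a six-membered Friedel–Crafts closure; while C3B carries only an ethynyl group there is no such trap. The C4B handle is therefore spent early.

**Handles on ring B (8 ⇐ 7 ⇐ 6 ⇐ 5 ⇐ 4).** The C4B formyl group is masked as a vinyl group (Stille coupling of triflate 4 to 5) while the C3B ester is reduced (6) and homologated to the alkyne (7). Oxidative cleavage then gives 8. A vinyl group is inert to hydride and to the diazophosphonate; a formyl group would not be.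

**Ring B from the chiral pool (4 ⇐ 3 ⇐ 2 ⇐ 1).** C3B–C3aB is cut as an oxidative 1,2-aryl shift of flavanone triflate 3. Compound 3 comes from (S)-naringenin 1 by methylation of the two non-chelated phenols (2) and triflation of the chelated one.

**Chiral reagent (14 ⇐ 12 + 13).** The sulfonium salt is made in one step from isothiocineole 12 and 4-methoxybenzyl alcohol 13. It serves both annulations, because rings A and C have the same absolute sense.

## Roads not taken

**Alternative 1:** The cut is at C3A–C3aA and at the C2A–aryl bond. Arene A would arrive as triflate A2, the C2A–C3A unit as styrylboronate A3, and the anisyl group as 4-methoxyphenyllithium A4. A4 and A3 form a boron ate complex; under palladium catalysis with a chiral ferrocene bisphosphine the aryl–palladium from A2 adds to the alkene while the anisyl group shifts from boron to C2A, giving boronate A1. Its merit is real: both centres of ring A are set in one step under ligand control, independent of any neighbouring ring. In this respect it is better than the chosen plan, which relies on a chiral reagent working beside a biasing ring B. Its weak points for this target are three. A2 is ortho,ortho-disubstituted. A β-aryl alkenylboronate is a reluctant partner in the metallate shift. Above all, A1 carries C4A only as an ester, so the C3B–C4A bond, and the same bond for ring C, is still unmade and would have to be formed at a stereocentre. The chosen plan sets against the better ring A control that it never forms C3B–C4A by coupling and that O1A and the C6A oxygen come differentiated.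

**Alternative 2:** The cut removes the three 4-methoxyphenyl groups from C2A, C2B and C2C. Tris-acid A6 would lose three molecules of CO2 under visible-light photoredox and nickel catalysis, and each α-oxy C2 radical would be arylated by 4-bromoanisole A7 to give A5. α-Oxy radicals are ideal for this coupling, capture trans to the C3 substituent is expected, and no C2 configuration need be carried. For the three aryl groups it is more step-economical than the chosen plan. But A6 already contains all three rings, both inter-ring bonds and the three non-correctable C3 centres, so the hard part is untouched. Three couplings in one flask multiply losses to protodecarboxylation and to minor diastereomers. A5 also still lacks the styryl arm. The chosen plan brings each anisyl group in with a ring-forming event (from naringenin and with the ylide), so it pays no separate steps for them.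

**Alternative 3:** The cut is C3B–C3aB. Flavanone triflate A9, treated with PhI(OAc)2 and acid in trimethyl orthoformate, undergoes the C4 to C3 shift of C4a and gives ester A8. It is as good as anything available for ring B: C2B comes from the chiral pool, C3B is set trans, and both handles are in place. It is in fact adopted here (A9 and A8 are compounds 3 and 4). As the step that carries the strategy it falls short, because it delivers only ring B and leaves open how an arene is attached to C3B. The chosen plan answers that question by turning the ester carbon itself into C4A. It shares with this alternative the risk of the aryl shift (see step 3 below).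

Key step: step 13

**Assumptions and notation**

- (S)-Naringenin 1 is taken to be available in high enantiomeric purity.
- The benzylide of isothiocineole is taken to react on the same face toward a quinone methide as toward aldehydes, which on the model used here means the (1S,4S,5S) sulfide leads to (2R,3R). If the sense is the reverse, the (1R,4R,5R) sulfide from (R)-limonene takes its place and nothing else changes.
- 3,4-Diacetoxystyrene 33 is taken as a purchasable, stabilised monomer.
- [BC] stands for the (2S,3S)-4-[(2R,3R)-4-bromo-6-methoxy-2-(4-methoxyphenyl)-2,3-dihydrobenzofuran-3-yl]-6-methoxy-2-(4-methoxyphenyl)-2,3-dihydrobenzofuran-3-yl group (rings B and C joined through C4B–C3C, attached through C3B).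

## Route

Step 1
Reactants: 1 (S)-naringenin
Product: 2 (S)-4',7-di-O-methylnaringenin
Conditions: CH2N2, Et2O–MeOH, 0 °C to rt
Reagents that add atoms: diazomethane, C=[N+]=[N-]
Why: O-Methylation of the two acidic phenols by diazomethane; the 5-hydroxyl is held in a hydrogen bond to the C4 carbonyl and stays free, and the absence of base avoids retro-oxa-Michael opening to the chalcone, which would racemise C2.

Step 2
Reactants: 2 (S)-4',7-di-O-methylnaringenin
Product: 3 (S)-4',7-di-O-methylnaringenin 5-triflate
Conditions: Tf2O, pyridine, CH2Cl2, 0 °C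
Reagents that add atoms: trifluoromethanesulfonic anhydride, O=S(=O)(OS(=O)(=O)C(F)(F)F)C(F)(F)F
Why: Sulfonylation of the only remaining phenol turns the C5 oxygen into the later C4B handle; pyridine at 0 °C is too weak a base to open the flavanone.

Step 3
Reactants: 3 (S)-4',7-di-O-methylnaringenin 5-triflate
Product: 4 methyl trans-(2S,3S)-6-methoxy-2-(4-methoxyphenyl)-4-triflyloxy-2,3-dihydrobenzofuran-3-carboxylate
Conditions: PhI(OAc)2, H2SO4 (cat.), HC(OMe)3, rt
Reagents that add atoms: trimethyl orthoformate, COC(OC)OC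
Why: Hypervalent-iodine oxidative ring contraction of a flavanone: the enol ether of the ketal is iodinated at C3 trans to the C2 aryl group, C4a migrates from C4 to C3 with loss of iodobenzene, and the dimethoxycarbenium ion collapses to the methyl ester. C2 is untouched, and the new C3 centre is trans to it through the anti migration and the stability of the trans ester.

Step 4
Reactants: 4 ring B ester triflate
Product: 5 methyl (2S,3S)-4-ethenyl-6-methoxy-2-(4-methoxyphenyl)-2,3-dihydrobenzofuran-3-carboxylate
Conditions: Bu3SnCH=CH2, Pd(PPh3)4 (5 mol%), LiCl, 1,4-dioxane, 95 °C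
Reagents that add atoms: tributyl(vinyl)stannane, C=C[Sn](CCCC)(CCCC)CCCC
Why: Stille coupling of an aryl triflate; the neutral medium spares the epimerisable β-aryloxy ester, and the vinyl group is a masked formyl group that is inert to the next two steps.

Step 5
Reactants: 5 ring B vinyl ester
Product: 6 (2S,3S)-4-ethenyl-6-methoxy-2-(4-methoxyphenyl)-2,3-dihydrobenzofuran-3-carbaldehyde
Conditions: i-Bu2AlH (1.1 equiv), CH2Cl2, −78 °C; aq. potassium sodium tartrate
Reagents that add atoms: none
Why: Partial reduction of the ester through the aluminium hemiacetal, which is stable at −78 °C; the aldehyde is used crude to limit enolisation toward O1B.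

Step 6
Reactants: 6 ring B vinyl aldehyde
Product: 7 (2S,3S)-4-ethenyl-3-ethynyl-6-methoxy-2-(4-methoxyphenyl)-2,3-dihydrobenzofuran
Conditions: MeC(O)C(N2)P(O)(OMe)2, K2CO3, MeOH, 0 °C to rt
Reagents that add atoms: dimethyl (1-diazo-2-oxopropyl)phosphonate, CC(=O)C(=[N+]=[N-])P(=O)(OC)OC
Why: Ohira–Bestmann alkynylation (Seyferth–Gilbert homologation under carbonate) adds the carbon that becomes C5A; any epimerisation at C3B returns to the stable trans isomer.

Step 7
Reactants: 7 ring B vinyl alkyne
Product: 8 (2S,3S)-3-ethynyl-6-methoxy-2-(4-methoxyphenyl)-2,3-dihydrobenzofuran-4-carbaldehyde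
Conditions: OsO4 (2 mol%), NaIO4, 2,6-lutidine, 1,4-dioxane–H2O, rt
Reagents that add atoms: sodium periodate, [Na+].[O-]I(=O)(=O)=O
Why: Lemieux–Johnson cleavage; OsO4 dihydroxylates the styrene-type alkene much faster than the terminal alkyne, and periodate cleaves the diol to the aryl aldehyde whose carbon becomes C3C.

Step 8
Reactants: 8 ring B 4-carbaldehyde; 9 3-bromo-5-methoxyphenol
Product: 11 ring C aryl(tosyl)methyl phenol sulfone, via carbinol 10 (not isolated)
Conditions: 9, EtMgBr (1 equiv), Et2O then toluene, 0 °C; 8, rt; then p-TolSO2H, CH2Cl2, 0 °C to rt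
Reagents that add atoms: p-toluenesulfinic acid, Cc1ccc(S(=O)O)cc1
Why: Ortho-specific hydroxyalkylation of a magnesium phenoxide by an aldehyde through a six-membered chelate forms C3C–C3aC at the ortho position para to methoxy, not at the one between the two oxygens. The sulfinic acid then ionises the diaryl carbinol and traps it as a bench-stable sulfone; the sp3 centre made here is erased in step 10, so its configuration does not matter.

Step 9
Reactants: 12 (1S,4S,5S)-isothiocineole; 13 4-methoxybenzyl alcohol
Product: 14 (1S,4S,5S,6S)-6-(4-methoxybenzyl)isothiocineolium tetrafluoroborate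
Conditions: HBF4·OEt2, CH2Cl2, 0 °C to rt
Reagents that add atoms: tetrafluoroboric acid (diethyl ether complex), [H+].F[B-](F)(F)F
Why: S-Alkylation of the sulfide by the 4-methoxybenzyl cation; only the exo lone pair of the bicyclic sulfide is open, so one configuration at sulfur results.

Step 10
Reactants: 11 ring C sulfone; 14 sulfonium salt
Product: 16 [BC]-ethyne, via o-quinone methide 15 (not isolated)
Conditions: Cs2CO3, MeCN, 0 °C to rt
Reagents that add atoms: none
Why: Formal [4+1] annulation of a sulfonium ylide with an o-quinone methide: carbonate expels sulfinate from the phenoxide of 11 and deprotonates 14, the ylide adds to the methide carbon (C2C–C3C), and the phenoxide displaces the sulfide with inversion (O1C–C2C). The ylide carbon reacts on the face remote from the gem-dimethyl bridge of the sulfide, which fixes C2C as R; the anti approach of the two aryl groups places C3C trans to it (R).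

Step 11
Reactants: 16 [BC]-ethyne; 17 trichloroacetyl chloride
Product: 18 4,4-dichloro-3-[BC]cyclobut-2-en-1-one
Conditions: Zn(Cu), Et2O–DME, rt
Reagents that add atoms: none
Why: [2+2] Cycloaddition of dichloroketene, made in the flask by zinc dechlorination of 17, to the terminal alkyne; the ketene carbonyl carbon bonds to the unsubstituted alkyne carbon, so the substituent ends on C3, and DME ties up ZnCl2 away from the benzylic ethers.

Step 12
Reactants: 18 dichlorocyclobutenone
Product: 19 3-[BC]cyclobut-2-en-1-one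
Conditions: Zn, AcOH, TMEDA, EtOH, 0 °C to rt
Reagents that add atoms: none
Why: Reductive removal of both α-chlorines by zinc through the zinc enolate; the amine-buffered acid keeps the medium mild, so C3B and the aryl bromide are untouched.

Step 13
Reactants: 19 3-[BC]cyclobut-2-en-1-one; 20 ethoxyacetylene
Product: 25 3-ethoxy-5-[BC]phenol, via vinylketene 21 (not isolated), via 4-vinylcyclobutenone 22 (not isolated), via dienylketene 23 (not isolated), via cyclohexadienone 24 (not isolated)
Conditions: 20 (3 equiv), toluene, 80 °C, sealed tube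
Reagents that add atoms: none
Why: Heating opens the strained enone 19 by four-electron electrocyclic cleavage of its C1–C4 bond to vinylketene 21. The electron-rich alkyne 20 then adds across the ketene C=C bond in a regioselective [2+2] step, its unsubstituted carbon bonding to the ketene carbonyl carbon (C7aA–C7A) and its ethoxy-bearing carbon to the ketene α-carbon (C5A–C6A), to give 4-vinylcyclobutenone 22. A second four-electron opening gives dienylketene 23, whose ketene carbon and methylene terminus are joined by thermal disrotatory six-electron electrocyclisation (C7aA–C3aA); this closes the benzo ring of ring A as cyclohexadienone 24, which tautomerises to phenol 25. The closest known reaction is the Danheiser benzannulation of 3-alkylcyclobutenones with alkoxyacetylenes to 5-substituted resorcinol monoethers. No stereocentre is formed; the step only has to leave C3B alone, which is vinylogously acidic in 19, and the neutral aprotic medium together with trans being the stable arrangement should secure that. The selectivity needed is regiochemical: the polarity of the ketene–ynol ether addition places the ketene oxygen on C7aA as the free hydroxyl (future O1A) and the alkyne oxygen on C6A as the ethyl ether, with C4A meta to both. Because the opening of 22 is reversible, the dienylketene isomer that cannot cyclise returns and is funnelled through 23. An excess of 20 keeps 21 from acylating the product phenol.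

Step 14
Reactants: 25 3-ethoxy-5-[BC]phenol; 26 3,5-dimethoxybenzaldehyde
Product: 28 ring A aryl(tosyl)methyl phenol sulfone, via carbinol 27 (not isolated)
Conditions: 25, EtMgBr (1 equiv), Et2O then toluene, 0 °C; 26, rt; then p-TolSO2H, CH2Cl2, 0 °C to rt
Reagents that add atoms: p-toluenesulfinic acid, Cc1ccc(S(=O)O)cc1
Why: The same magnesium phenoxide ortho-hydroxyalkylation forms C3aA–C3A at the ortho position para to ethoxy (C7A lies between the two oxygens), and the carbinol is exchanged to the sulfone. The acid can only open the three dihydrobenzofurans at C2, which reclose trans, and no arene carbon can reach a cation at C3A.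

Step 15
Reactants: 28 ring A sulfone; 14 sulfonium salt
Product: 30 tris(dihydrobenzofuran) bromide, via o-quinone methide 29 (not isolated)
Conditions: Cs2CO3, MeCN, 0 °C to rt
Reagents that add atoms: none
Why: Second formal [4+1] annulation of the sulfonium ylide with an o-quinone methide, forming C2A–C3A and O1A–C2A. C2A (R) is set by the face of the ylide fixed by the sulfide, and C3A (R) by the trans-leading approach, as in step 10.

Step 16
Reactants: 30 tris(dihydrobenzofuran) bromide
Product: 31 octaphenol bromide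
Conditions: BBr3 (excess), CH2Cl2, −78 °C to rt; then MeOH, H2O
Reagents that add atoms: none
Why: Lewis acid cleavage of the seven methyl ethers and the ethyl ether; no alkene is present yet, and any opening of a benzylic C2–O1 bond recloses trans under control of the fixed C3 centre.

Step 17
Reactants: 31 octaphenol bromide
Product: 32 octaacetate bromide
Conditions: Ac2O, pyridine, DMAP (cat.), rt
Reagents that add atoms: acetic anhydride, CC(=O)OC(C)=O
Why: Peracetylation makes the polyphenol soluble, stable to air and compatible with the palladium step.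

Step 18
Reactants: 32 octaacetate bromide; 33 3,4-diacetoxystyrene
Product: 34 decaacetate of the target
Conditions: Pd(OAc)2 (10 mol%), P(t-Bu)3·HBF4, Cy2NMe, 1,4-dioxane, 80 °C
Reagents that add atoms: none
Why: Heck reaction at C4C; syn insertion and syn β-hydride elimination give the (E)-stilbene, the bulky electron-rich phosphine handles the ortho-flanked bromide, and the amine base leaves aryl acetates intact.

Step 19
Reactants: 34 decaacetate
Product: 35 CNP0099535.1
Conditions: K2CO3 (cat.), MeOH (degassed), 0 °C to rt; then Amberlite IR-120 (H+ form)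
Reagents that add atoms: none
Why: Base-catalysed transesterification of the ten aryl acetates to methyl acetate; cold, oxygen-free conditions and neutralisation on an acidic resin protect the catechol and the stilbene beside ring C.

## Compound list

1 | (S)-naringenin, (2S)-5,7-dihydroxy-2-(4-hydroxyphenyl)chroman-4-one | O=C1C[C@@H](c2ccc(O)cc2)Oc2cc(O)cc(O)c12 | starting material
2 | (2S)-5-hydroxy-7-methoxy-2-(4-methoxyphenyl)chroman-4-one | O=C1C[C@@H](c2ccc(OC)cc2)Oc2cc(OC)cc(O)c12 | intermediate
3 | (2S)-7-methoxy-2-(4-methoxyphenyl)-4-oxochroman-5-yl trifluoromethanesulfonate | O=C1C[C@@H](c2ccc(OC)cc2)Oc2cc(OC)cc(OS(=O)(=O)C(F)(F)F)c12 | intermediate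
4 | methyl (2S,3S)-6-methoxy-2-(4-methoxyphenyl)-4-[(trifluoromethanesulfonyl)oxy]-2,3-dihydrobenzofuran-3-carboxylate (2,3-trans) | COc1ccc([C@H]2Oc3cc(OC)cc(OS(=O)(=O)C(F)(F)F)c3[C@@H]2C(=O)OC)cc1 | intermediate
5 | methyl (2S,3S)-4-ethenyl-6-methoxy-2-(4-methoxyphenyl)-2,3-dihydrobenzofuran-3-carboxylate | COc1ccc([C@H]2Oc3cc(OC)cc(C=C)c3[C@@H]2C(=O)OC)cc1 | intermediate
6 | (2S,3S)-4-ethenyl-6-methoxy-2-(4-methoxyphenyl)-2,3-dihydrobenzofuran-3-carbaldehyde | COc1ccc([C@H]2Oc3cc(OC)cc(C=C)c3[C@@H]2C=O)cc1 | intermediate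
7 | (2S,3S)-4-ethenyl-3-ethynyl-6-methoxy-2-(4-methoxyphenyl)-2,3-dihydrobenzofuran | COc1ccc([C@H]2Oc3cc(OC)cc(C=C)c3[C@@H]2C#C)cc1 | intermediate
8 | (2S,3S)-3-ethynyl-6-methoxy-2-(4-methoxyphenyl)-2,3-dihydrobenzofuran-4-carbaldehyde | COc1ccc([C@H]2Oc3cc(OC)cc(C=O)c3[C@@H]2C#C)cc1 | intermediate
9 | 3-bromo-5-methoxyphenol | COc1cc(O)cc(Br)c1 | starting material
10 | (2-bromo-6-hydroxy-4-methoxyphenyl)[(2S,3S)-3-ethynyl-6-methoxy-2-(4-methoxyphenyl)-2,3-dihydrobenzofuran-4-yl]methanol, both carbinol epimers | COc1ccc([C@H]2Oc3cc(OC)cc(C(O)c4c(Br)cc(OC)cc4O)c3[C@@H]2C#C)cc1 | intermediate (not isolated)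
11 | 3-bromo-5-methoxy-2-{[(2S,3S)-3-ethynyl-6-methoxy-2-(4-methoxyphenyl)-2,3-dihydrobenzofuran-4-yl](4-methylbenzenesulfonyl)methyl}phenol, both epimers at the sulfonyl carbon | COc1ccc([C@H]2Oc3cc(OC)cc(C(c4c(Br)cc(OC)cc4O)S(=O)(=O)c4ccc(C)cc4)c3[C@@H]2C#C)cc1 | intermediate
12 | (1S,4S,5S)-4,7,7-trimethyl-6-thiabicyclo[3.2.1]octane (isothiocineole from (S)-limonene) | C[C@H]1CC[C@H]2C[C@@H]1SC2(C)C | starting material
13 | 4-methoxybenzyl alcohol | COc1ccc(CO)cc1 | starting material
14 | (1S,4S,5S,6S)-6-(4-methoxybenzyl)-4,7,7-trimethyl-6-thiabicyclo[3.2.1]octan-6-ium tetrafluoroborate (benzyl group exo) | C[C@H]1CC[C@H]2C[C@@H]1[S@+](Cc1ccc(OC)cc1)C2(C)C.F[B-](F)(F)F | intermediate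
15 | (6E)-5-bromo-6-{[(2S,3S)-3-ethynyl-6-methoxy-2-(4-methoxyphenyl)-2,3-dihydrobenzofuran-4-yl]methylidene}-3-methoxycyclohexa-2,4-dien-1-one | COc1ccc([C@H]2Oc3cc(OC)cc(/C=C4\C(=O)C=C(OC)C=C4Br)c3[C@@H]2C#C)cc1 | intermediate (not isolated)
16 | (2S,3S)-4-[(2R,3R)-4-bromo-6-methoxy-2-(4-methoxyphenyl)-2,3-dihydrobenzofuran-3-yl]-3-ethynyl-6-methoxy-2-(4-methoxyphenyl)-2,3-dihydrobenzofuran ([BC]-ethyne) | COc1ccc([C@H]2Oc3cc(OC)cc([C@@H]4c5c(Br)cc(OC)cc5O[C@H]4c4ccc(OC)cc4)c3[C@@H]2C#C)cc1 | intermediate
17 | trichloroacetyl chloride | ClC(=O)C(Cl)(Cl)Cl | starting material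
18 | 4,4-dichloro-3-[BC]cyclobut-2-en-1-one (C3B is R by the sequence rules here; arrangement unchanged) | COc1ccc([C@H]2Oc3cc(OC)cc([C@@H]4c5c(Br)cc(OC)cc5O[C@H]4c4ccc(OC)cc4)c3[C@@H]2C2=CC(=O)C2(Cl)Cl)cc1 | intermediate
19 | 3-[BC]cyclobut-2-en-1-one | COc1ccc([C@H]2Oc3cc(OC)cc([C@@H]4c5c(Br)cc(OC)cc5O[C@H]4c4ccc(OC)cc4)c3[C@@H]2C2=CC(=O)C2)cc1 | intermediate
20 | ethoxyacetylene (ethoxyethyne) | C#COCC | starting material
21 | 3-[BC]buta-1,3-dien-1-one (vinylketene) | COc1ccc([C@H]2Oc3cc(OC)cc([C@@H]4c5c(Br)cc(OC)cc5O[C@H]4c4ccc(OC)cc4)c3[C@@H]2C(=C)C=C=O)cc1 | intermediate (not isolated)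
22 | 3-ethoxy-4-(1-[BC]ethenyl)cyclobut-2-en-1-one, either configuration at C4 of the four-membered ring | COc1ccc([C@H]2Oc3cc(OC)cc([C@@H]4c5c(Br)cc(OC)cc5O[C@H]4c4ccc(OC)cc4)c3[C@@H]2C(=C)C2C(=O)C=C2OCC)cc1 | intermediate (not isolated)
23 | (3E)-3-ethoxy-5-[BC]hexa-1,3,5-trien-1-one (dienylketene, chain ends cis on C3=C4) | COc1ccc([C@H]2Oc3cc(OC)cc([C@@H]4c5c(Br)cc(OC)cc5O[C@H]4c4ccc(OC)cc4)c3[C@@H]2C(=C)/C=C(OCC)\C=C=O)cc1 | intermediate (not isolated)
24 | 3-ethoxy-5-[BC]cyclohexa-2,4-dien-1-one | COc1ccc([C@H]2Oc3cc(OC)cc([C@@H]4c5c(Br)cc(OC)cc5O[C@H]4c4ccc(OC)cc4)c3[C@@H]2C2=CC(OCC)=CC(=O)C2)cc1 | intermediate (not isolated)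
25 | 3-ethoxy-5-[BC]phenol | COc1ccc([C@H]2Oc3cc(OC)cc([C@@H]4c5c(Br)cc(OC)cc5O[C@H]4c4ccc(OC)cc4)c3[C@@H]2c2cc(O)cc(OCC)c2)cc1 | intermediate
26 | 3,5-dimethoxybenzaldehyde | COc1cc(C=O)cc(OC)c1 | starting material
27 | 2-[(3,5-dimethoxyphenyl)(hydroxy)methyl]-5-ethoxy-3-[BC]phenol, both carbinol epimers | COc1ccc([C@H]2Oc3cc(OC)cc([C@@H]4c5c(Br)cc(OC)cc5O[C@H]4c4ccc(OC)cc4)c3[C@@H]2c2cc(OCC)cc(O)c2C(O)c2cc(OC)cc(OC)c2)cc1 | intermediate (not isolated)
28 | 2-[(3,5-dimethoxyphenyl)(4-methylbenzenesulfonyl)methyl]-5-ethoxy-3-[BC]phenol, both epimers at the sulfonyl carbon | COc1ccc([C@H]2Oc3cc(OC)cc([C@@H]4c5c(Br)cc(OC)cc5O[C@H]4c4ccc(OC)cc4)c3[C@@H]2c2cc(OCC)cc(O)c2C(c2cc(OC)cc(OC)c2)S(=O)(=O)c2ccc(C)cc2)cc1 | intermediate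
29 | (6Z)-6-[(3,5-dimethoxyphenyl)methylidene]-3-ethoxy-5-[BC]cyclohexa-2,4-dien-1-one | COc1ccc([C@H]2Oc3cc(OC)cc([C@@H]4c5c(Br)cc(OC)cc5O[C@H]4c4ccc(OC)cc4)c3[C@@H]2C2=CC(OCC)=CC(=O)/C2=C\c2cc(OC)cc(OC)c2)cc1 | intermediate (not isolated)
30 | (2R,3R)-3-(3,5-dimethoxyphenyl)-6-ethoxy-2-(4-methoxyphenyl)-4-[BC]-2,3-dihydrobenzofuran (ring A 2R,3R; ring B 2S,3S; ring C 2R,3R with Br on C4C) | COc1ccc([C@H]2Oc3cc(OC)cc([C@@H]4c5c(Br)cc(OC)cc5O[C@H]4c4ccc(OC)cc4)c3[C@@H]2c2cc(OCC)cc3c2[C@@H](c2cc(OC)cc(OC)c2)[C@H](c2ccc(OC)cc2)O3)cc1 | intermediate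
31 | octaphenol: 30 with its seven methyl ethers and its ethyl ether cleaved, bromine on C4C kept | Oc1ccc([C@H]2Oc3cc(O)cc([C@@H]4c5c(Br)cc(O)cc5O[C@H]4c4ccc(O)cc4)c3[C@@H]2c2cc(O)cc3c2[C@@H](c2cc(O)cc(O)c2)[C@H](c2ccc(O)cc2)O3)cc1 | intermediate
32 | octaacetate of 31 | CC(=O)Oc1ccc([C@H]2Oc3cc(OC(C)=O)cc([C@@H]4c5c(Br)cc(OC(C)=O)cc5O[C@H]4c4ccc(OC(C)=O)cc4)c3[C@@H]2c2cc(OC(C)=O)cc3c2[C@@H](c2cc(OC(C)=O)cc(OC(C)=O)c2)[C@H](c2ccc(OC(C)=O)cc2)O3)cc1 | intermediate
33 | 3,4-diacetoxystyrene (4-ethenyl-1,2-phenylene diacetate) | C=Cc1ccc(OC(C)=O)c(OC(C)=O)c1 | starting material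
34 | decaacetate of 35 ((E)-3,4-diacetoxystyryl on C4C) | CC(=O)Oc1ccc([C@H]2Oc3cc(OC(C)=O)cc([C@@H]4c5c(/C=C/c6ccc(OC(C)=O)c(OC(C)=O)c6)cc(OC(C)=O)cc5O[C@H]4c4ccc(OC(C)=O)cc4)c3[C@@H]2c2cc(OC(C)=O)cc3c2[C@@H](c2cc(OC(C)=O)cc(OC(C)=O)c2)[C@H](c2ccc(OC(C)=O)cc2)O3)cc1 | intermediate
35 | CNP0099535.1 (ring A 2R,3R; ring B 2S,3S; ring C 2R,3R; E-alkene) | Oc1ccc([C@H]2Oc3cc(O)cc([C@@H]4c5c(/C=C/c6ccc(O)c(O)c6)cc(O)cc5O[C@H]4c4ccc(O)cc4)c3[C@@H]2c2cc(O)cc3c2[C@@H](c2cc(O)cc(O)c2)[C@H](c2ccc(O)cc2)O3)cc1 | target

## Step count and risks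

Total step count: 19. Longest linear sequence: 18 steps (1 to 35 through steps 1–8 and 10–19); step 9 is the one-step side branch to 14.

**Step 13 (key step).** The most likely failure is that vinylketene 21 is used up faster by side reactions than by the alkyne. Ethoxyacetylene is lost by retro-ene fragmentation on long heating, and the product phenol can be acylated by 21. Prolonged heating may also erode C3B through the dienol of 19. Fallback, from 16 to 25: Markovnikov hydroxycarbonylation of the alkyne (Pd(OAc)2, 2-pyridyldiphenylphosphine, MeSO3H, CO, aqueous acetone) gives 2-[BC]prop-2-enoic acid F1. Its acid chloride ((COCl)2) with diazomethane gives 1-diazo-3-[BC]but-3-en-2-one F2. Irradiation of F2 (300 nm) with 20 at room temperature triggers a photochemical Wolff rearrangement to the same vinylketene 21 without heat; brief warming completes the cascade to 25.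

**Step 3.** The electron-rich 4-methoxyphenyl group may migrate from C2 to C3 (isoflavone formation), or the flavanone may be dehydrogenated, in competition with the C4a shift, which the ortho triflate slows. Fallback, from 3 to 4: deacylative diazo transfer (LiN(SiMe3)2, CF3CO2CH2CF3, −78 °C; then MsN3, Et3N) gives (2R)-3-diazo-7-methoxy-2-(4-methoxyphenyl)-4-oxochroman-5-yl triflate F3. Photolysis in methanol (Wolff rearrangement, in which only C4a can migrate) gives 4 together with its cis epimer, methyl (2S,3R)-ester F4. Brief treatment with DBU converts F4 into 4.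

**Step 6.** Carbonate may enolise aldehyde 6 toward O1B; β-elimination then opens the furan ring, and reclosure has no memory of C2B, so enantiomeric purity is lost. Fallback, from 6 to 7: Corey–Fuchs olefination under neutral conditions (CBr4, PPh3, CH2Cl2, 0 °C) gives (2S,3S)-3-(2,2-dibromoethenyl)-4-ethenyl-6-methoxy-2-(4-methoxyphenyl)-2,3-dihydrobenzofuran F5. n-BuLi (2.1 equiv, THF, −78 °C) converts F5 into 7.

**Step 14 (the same question arises in step 8).** Hydroxyalkylation may go to the wrong ortho position (C7A) or fail, because C3aA is flanked by the bulky C4A substituent and the aldehyde is large. Fallback, from 25 to 28: ortho-formylation with the smallest electrophile (MgCl2, Et3N, paraformaldehyde, MeCN, reflux) gives 4-ethoxy-2-hydroxy-6-[BC]benzaldehyde F6. Addition of 3,5-dimethoxyphenylmagnesium bromide (2.2 equiv, THF, 0 °C) to F6 gives carbinol 27, which p-TolSO2H converts into 28 as in the main route.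

**Step 15 (the same holds for step 10).** Facial selectivity may be poor. The sulfide controls the ylide carbon, but the face of quinone methide 29 that is attacked is also biased by the neighbouring ring B, and the two influences may oppose each other. O-Alkylation of the phenoxide by 14 is a second drain. Fallback, from 27 to 30, with catalyst control of C3A:
- MnO2 oxidises 27 (isolated by aqueous work-up) to the (3,5-dimethoxyphenyl) aryl ketone F7.
- 4-Methoxybenzyl chloride and K2CO3 give its 4-methoxybenzyl ether F8.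
- N2H4·H2O gives hydrazone F9.
- MnO2 oxidises F9 to the diaryldiazomethane F10, which is not isolated.
- Rh2(R-PTAD)4, or its mirror image, whichever delivers 3R, effects donor/donor carbene insertion into the benzylic C–H bond and gives the cis-(2S,3R) ring A compound F11.
- CF3CO2H (cat.) in CH2Cl2 equilibrates C2A and gives trans 30.

## Further compounds

F1 | step 13 | 2-[BC]prop-2-enoic acid (C3B is R by the sequence rules; arrangement as in 16) | COc1ccc([C@H]2Oc3cc(OC)cc([C@@H]4c5c(Br)cc(OC)cc5O[C@H]4c4ccc(OC)cc4)c3[C@@H]2C(=C)C(=O)O)cc1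
F2 | step 13 | 1-diazo-3-[BC]but-3-en-2-one (C3B is R by the sequence rules; arrangement as in 16) | COc1ccc([C@H]2Oc3cc(OC)cc([C@@H]4c5c(Br)cc(OC)cc5O[C@H]4c4ccc(OC)cc4)c3[C@@H]2C(=C)C(=O)C=[N+]=[N-])cc1
F3 | step 3 | (2R)-3-diazo-7-methoxy-2-(4-methoxyphenyl)-4-oxochroman-5-yl trifluoromethanesulfonate (arrangement at C2 as in 3) | O=C1C(=[N+]=[N-])[C@@H](c2ccc(OC)cc2)Oc2cc(OC)cc(OS(=O)(=O)C(F)(F)F)c12
F4 | step 3 | methyl (2S,3R)-6-methoxy-2-(4-methoxyphenyl)-4-[(trifluoromethanesulfonyl)oxy]-2,3-dihydrobenzofuran-3-carboxylate (2,3-cis) | COc1ccc([C@H]2Oc3cc(OC)cc(OS(=O)(=O)C(F)(F)F)c3[C@H]2C(=O)OC)cc1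
F5 | step 6 | (2S,3S)-3-(2,2-dibromoethenyl)-4-ethenyl-6-methoxy-2-(4-methoxyphenyl)-2,3-dihydrobenzofuran | COc1ccc([C@H]2Oc3cc(OC)cc(C=C)c3[C@@H]2C=C(Br)Br)cc1
F6 | step 14 | 4-ethoxy-2-hydroxy-6-[BC]benzaldehyde | COc1ccc([C@H]2Oc3cc(OC)cc([C@@H]4c5c(Br)cc(OC)cc5O[C@H]4c4ccc(OC)cc4)c3[C@@H]2c2cc(OCC)cc(O)c2C=O)cc1
F7 | step 15 | (3,5-dimethoxyphenyl)(4-ethoxy-2-hydroxy-6-[BC]phenyl)methanone | COc1ccc([C@H]2Oc3cc(OC)cc([C@@H]4c5c(Br)cc(OC)cc5O[C@H]4c4ccc(OC)cc4)c3[C@@H]2c2cc(OCC)cc(O)c2C(=O)c2cc(OC)cc(OC)c2)cc1
F8 | step 15 | (3,5-dimethoxyphenyl){4-ethoxy-2-[(4-methoxybenzyl)oxy]-6-[BC]phenyl}methanone | COc1ccc([C@H]2Oc3cc(OC)cc([C@@H]4c5c(Br)cc(OC)cc5O[C@H]4c4ccc(OC)cc4)c3[C@@H]2c2cc(OCC)cc(OCc4ccc(OC)cc4)c2C(=O)c2cc(OC)cc(OC)c2)cc1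
F9 | step 15 | hydrazone of F8 (either C=N geometry) | COc1ccc([C@H]2Oc3cc(OC)cc([C@@H]4c5c(Br)cc(OC)cc5O[C@H]4c4ccc(OC)cc4)c3[C@@H]2c2cc(OCC)cc(OCc4ccc(OC)cc4)c2C(=NN)c2cc(OC)cc(OC)c2)cc1
F10 | step 15 | diazo(3,5-dimethoxyphenyl){4-ethoxy-2-[(4-methoxybenzyl)oxy]-6-[BC]phenyl}methane | COc1ccc([C@H]2Oc3cc(OC)cc([C@@H]4c5c(Br)cc(OC)cc5O[C@H]4c4ccc(OC)cc4)c3[C@@H]2c2cc(OCC)cc(OCc4ccc(OC)cc4)c2C(=[N+]=[N-])c2cc(OC)cc(OC)c2)cc1
F11 | step 15 | (2S,3R)-3-(3,5-dimethoxyphenyl)-6-ethoxy-2-(4-methoxyphenyl)-4-[BC]-2,3-dihydrobenzofuran (ring A 2,3-cis epimer of 30) | COc1ccc([C@H]2Oc3cc(OC)cc([C@@H]4c5c(Br)cc(OC)cc5O[C@H]4c4ccc(OC)cc4)c3[C@@H]2c2cc(OCC)cc3c2[C@@H](c2cc(OC)cc(OC)c2)[C@@H](c2ccc(OC)cc2)O3)cc1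
A1 | alternative 1 | methyl 3-chloro-2-[1-(3,5-dimethoxyphenyl)-2-(4-methoxyphenyl)-2-(4,4,5,5-tetramethyl-1,3,2-dioxaborolan-2-yl)ethyl]-5-methoxybenzoate, configuration as in the SMILES | COC(=O)c1cc(OC)cc(Cl)c1[C@@H](c1cc(OC)cc(OC)c1)[C@H](c1ccc(OC)cc1)B1OC(C)(C)C(C)(C)O1
A2 | alternative 1 | methyl 3-chloro-5-methoxy-2-[(trifluoromethanesulfonyl)oxy]benzoate | COC(=O)c1cc(OC)cc(Cl)c1OS(=O)(=O)C(F)(F)F
A3 | alternative 1 | (E)-2-(3,5-dimethoxystyryl)-4,4,5,5-tetramethyl-1,3,2-dioxaborolane | COc1cc(/C=C/B2OC(C)(C)C(C)(C)O2)cc(OC)c1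
A4 | alternative 1 | 4-methoxyphenyllithium | [Li]c1ccc(OC)cc1
A5 | alternative 2 | permethylated tris(dihydrobenzofuran) with the three 4-methoxyphenyl groups and a methyl ester on C4C | COc1ccc([C@H]2Oc3cc(OC)cc([C@@H]4c5c(C(=O)OC)cc(OC)cc5O[C@H]4c4ccc(OC)cc4)c3[C@@H]2c2cc(OC)cc3c2[C@@H](c2cc(OC)cc(OC)c2)[C@H](c2ccc(OC)cc2)O3)cc1
A6 | alternative 2 | tris(dihydrobenzofuran-2-carboxylic acid) corresponding to A5, C2 centres undefined | OC(=O)C2Oc3cc(OC)cc([C@@H]4c5c(C(=O)OC)cc(OC)cc5OC4C(=O)O)c3[C@@H]2c2cc(OC)cc3c2[C@@H](c2cc(OC)cc(OC)c2)C(C(=O)O)O3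
A7 | alternative 2 | 4-bromoanisole | COc1ccc(Br)cc1
A8 | alternative 3 | methyl (2S,3S)-6-methoxy-2-(4-methoxyphenyl)-4-[(trifluoromethanesulfonyl)oxy]-2,3-dihydrobenzofuran-3-carboxylate (identical with 4) | COc1ccc([C@H]2Oc3cc(OC)cc(OS(=O)(=O)C(F)(F)F)c3[C@@H]2C(=O)OC)cc1
A9 | alternative 3 | (2S)-7-methoxy-2-(4-methoxyphenyl)-4-oxochroman-5-yl trifluoromethanesulfonate (identical with 3) | O=C1C[C@@H](c2ccc(OC)cc2)Oc2cc(OC)cc(OS(=O)(=O)C(F)(F)F)c12
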